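The data stem from a simulated flask from invented constants; scatter was added.

The books of this flask are kept in monomer, in percent of the solid monomer charged, and they are closed at 15 h.

| setting | midnight | autumn | dusk | flask |
|---|---|---|---|---|
| solid monomer | 1 M | 1 M | 1.5 M | 1.0 M |
| initiator | 1.2 mol% | 1.9 mol% | 2.5 mol% | 2.5 mol% |
| remark | run made earlier | run made earlier | run made earlier |  |
| time |  |  |  | 15 h |

| run | time / h | monomer in chains / % | free monomer / % | solid monomer / % |
|---|---|---|---|---|
| midnight | 0.833 | 0.8 | 4.2 | 97.3 |
| midnight | 2.50 | 0.2 | 9.2 | 90.8 |
| midnight | 4.00 | 0 | 11.1 | 87.1 |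
| midnight | 6.00 | 0 | 18.6 | 81.9 |
| midnight | 10.0 | 0.9 | 27.0 | 72.6 |
| midnight | 12.0 | 0 | 29.2 | 68.7 |
| midnight | 15.0 | 2.6 | 35.9 | 63.1 |
| autumn | 1.33 | 2.6 | 4.7 | 94.8 |
| autumn | 2.00 | 0.5 | 8.0 | 93.1 |
| autumn | 3.00 | 0 | 10.9 | 89.1 |
| autumn | 4.00 | 0 | 12.2 | 86.4 |
| autumn | 6.00 | 0 | 17.9 | 81.7 |
| autumn | 10.0 | 1.9 | 26.1 | 73.2 |
| autumn | 15.0 | 2.3 | 32.3 | 63.7 |
| dusk | 1.33 | 0 | 3.5 | 94.3 |
| dusk | 2.50 | 0.5 | 6.4 | 94.0 |
| dusk | 4.00 | 2.0 | 8.4 | 92.3 |
| dusk | 8.00 | 0 | 15.5 | 84.5 |
| dusk | 15.0 | 3.4 | 21.7 | 77.2 |

(readings scatter by 1 percentage point)

- solid, in amounts per volume of the solution: solid monomer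
- what may be going on: free monomer + initiator -> living end + monomer in chains; free monomer + living end -> monomer in chains + living end; solid monomer <-> free monomer
- at the start none of the solid monomer is in solution

1. monomer in chains at 15 h, in percent of the solid monomer charged
2. concentration of free monomer in solution at 4.0 h, in percent of saturation
3. the change that raises the amount of monomer in chains at 15 h, in percent of the solid monomer charged most ("none" if none brings more than 2 percentage points) (delta / epsilon / theta / none)
4. amount of monomer in chains at 15 h, in percent of the solid monomer charged, after delta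

- delta: doubling the amount of initiator, all else as stated
- epsilon: doubling the solubility of the solid monomer, all else as stated
- theta: doubling the dissolution coefficient of the solid monomer, all else as stated

Each unit of monomer stands in one of three entries: solid monomer, free monomer or monomer in chains. Both written chain steps lead from free monomer into chains, so the chain entry is the one to fill.

The first entry is read directly. The midnight and autumn runs have the flask's charge of solid monomer, and at 15 h they read 63.1 % and 63.7 % solid despite loadings of 1.2 mol% and 1.9 mol%. Their mean leaves 36.6 %: this is the dissolved share, the part of the charge no longer solid at that time, free or in chains. This flask differs from those runs in its initiator loading, so the same share is entered for it.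

The second entry is weak, since chains barely clear the scatter. The autumn reading, scaled to 2.5 mol%, gives 3.03 % by my reckoning, and twice that after delta. The balance, 33.6 %, stays free monomer. In the midnight run at 15.0 h, free monomer reads 35.9 %, far more than the 2.6 % in chains. Both chain steps use free monomer, and living ends come from one of them, so epsilon is my choice. The saturation entry stays open: midnight free monomer still climbs from 29.2 % to 35.9 %.

The forecast gave 3.5 %, 15 %, epsilon and 6.5 %, with the remark “Cs is poorly fixed”.

The flask gives 3.37 %, 24.9 % and 6.36 %, and the best change is epsilon, which gains 7.3 percentage points against 3 points for delta and 3.5 points for theta.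

    free monomer + initiator → living end + monomer in chains (k = 0.100 /M/h)
    free monomer + living end → monomer in chains + living end, rate k2*[living end]*[free monomer] (k = 2.70 /M/h)
    solid monomer ⇌ free monomer, rate k3*(cs3 - [free monomer]) while solid is left; crystals form when [free monomer] > cs3 (solubility = 0.530 M, k = 0.0720 /h)

At 15 h this flask holds 64.2 % solid, so its dissolved share is 35.8 %, against the 36.6 % carried over; that share splits into 32.4 % free and 3.37 % in chains. The neighbouring flask has the same charge and is left until 40 h, 2.67 times as long. It holds 31.9 % solid, so its dissolved share is 68.1 %, twice the carried value. Of that share, 33.7 % stands free and 34.4 % stands in chains, half of it.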